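**Retrosynthetic overview**
1. 12 ⇐ 11 (MOM removal) ⇐ 10 (cross-metathesis, allyl → prenyl) ⇐ 8 (aromatic Claisen, allyl from O5 to C6).
2. Key C–C disconnection at C3–C4 of coumarin 8: aldol-type (Perkin–Oglialoro) condensation of salicylaldehyde 3 with arylacetic acid 6; the lactone C–O bond closes in the same pot.
3. 3 ⇐ symmetric diol 2 (mono-O-allylation) ⇐ 2,4,6-trimethoxybenzaldehyde 1; 6 ⇐ 2,4-dihydroxyphenylacetic acid 4 (MOM protection).
4. Ring order: both benzene rings are bought; the only ring built is the pyran-2-one (step 5).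

Assumption: the target has no stereocentre and no stereogenic double bond (the prenyl alkene carries two identical methyls), so it is achiral and there is no enantiomer to control; 1 and 4 are taken as catalogue materials.

**Route**

Step 1
Reactants: 1 2,4,6-trimethoxybenzaldehyde
Product: 2 2,6-dihydroxy-4-methoxybenzaldehyde
Conditions: AlCl3 (4 equiv), CH2Cl2, 0 °C → rt, 16 h; then ice/2 M HCl
Reagents that add atoms: none
Why: Chelation-controlled Lewis-acid ether cleavage, in which Al(III) bound to the formyl oxygen activates only the two flanking ortho-methoxy groups for demethylation by chloride (as in the AlCl3 conversion of 2,6-dimethoxybenzaldehyde into 2,6-dihydroxybenzaldehyde), while the unchelated 4-OMe survives at room temperature and the symmetry of 1 removes any regiochemical question.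

Step 2
Reactants: 2 2,6-dihydroxy-4-methoxybenzaldehyde
Product: 3 2-(allyloxy)-6-hydroxy-4-methoxybenzaldehyde
Conditions: allyl bromide (1.05 equiv), K2CO3 (1.1 equiv), acetone, reflux
Reagents that add atoms: allyl bromide, C=CCBr
Why: Williamson ether synthesis on a symmetric diol, where either OH gives the same mono-ether and the remaining OH, locked in a hydrogen bond to the aldehyde, reacts much more slowly, so limiting allyl bromide gives mainly 3 (diallyl ether and recovered 2 are removed by chromatography) and the OH left free is the future lactone oxygen.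

Step 3
Reactants: 4 2,4-dihydroxyphenylacetic acid
Product: 5 methoxymethyl 2-[2,4-bis(methoxymethoxy)phenyl]acetate
Conditions: MOMCl (3.6 equiv), i-Pr2NEt (5 equiv), CH2Cl2, 0 °C → rt
Reagents that add atoms: chloromethyl methyl ether (MOMCl), COCCl
Why: Exhaustive O-alkylation with an α-chloro ether caps both phenols and the carboxylate, so the 2'-OH can neither lactonise to a benzofuranone nor interfere in the later condensation.

Step 4
Reactants: 5 methoxymethyl 2-[2,4-bis(methoxymethoxy)phenyl]acetate
Product: 6 2-[2,4-bis(methoxymethoxy)phenyl]acetic acid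
Conditions: LiOH·H2O (2 equiv), THF/H2O (3:1), 0 °C → rt; then cold 1 M HCl to pH 4, extract at once
Reagents that add atoms: water, O
Why: Saponification, in which the acetal ester is readily cleaved by hydroxide while aryl MOM ethers are inert to base, and the brief cold acidification to pH 4 frees the acid without touching the acetals.

Step 5
Reactants: 3 2-(allyloxy)-6-hydroxy-4-methoxybenzaldehyde; 6 2-[2,4-bis(methoxymethoxy)phenyl]acetic acid
Product: 8 5-(allyloxy)-3-[2,4-bis(methoxymethoxy)phenyl]-7-methoxy-2H-chromen-2-one, via mixed anhydride 7 (not isolated)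
Conditions: Ac2O (8 equiv), Et3N (3 equiv), 105–110 °C, 10 h, Ar
Reagents that add atoms: none
Why: Perkin–Oglialoro condensation, an intermolecular aldol-type condensation in which Et3N enolises mixed anhydride 7 (made in situ from 6 and Ac2O, its acetyl leaving again as acetic acid), the enolate adds to the aldehyde carbon of 3 to forge C3–C4, and dehydration plus acyl transfer to the only free ortho phenol closes the lactone, so the allyloxy group must end up at C5; allyl and MOM ethers tolerate Ac2O/Et3N at 110 °C.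

Step 6
Reactants: 8 5-(allyloxy)-3-[2,4-bis(methoxymethoxy)phenyl]-7-methoxy-2H-chromen-2-one
Product: 10 6-allyl-3-[2,4-bis(methoxymethoxy)phenyl]-5-hydroxy-7-methoxy-2H-chromen-2-one, via cyclohexadienone 9 (not isolated)
Conditions: PhNEt2, 195–200 °C, sealed tube, Ar, 4 h
Reagents that add atoms: none
Why: Aromatic Claisen rearrangement ([3,3]-sigmatropic), in which only C6 of the two positions ortho to O5 is unsubstituted (C4a is the ring fusion), so the allyl group is delivered exclusively to C6 and dienone 9 re-aromatises by enolisation, the basic solvent protecting the MOM acetals.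

Step 7
Reactants: 10 6-allyl-3-[2,4-bis(methoxymethoxy)phenyl]-5-hydroxy-7-methoxy-2H-chromen-2-one
Product: 11 3-[2,4-bis(methoxymethoxy)phenyl]-5-hydroxy-7-methoxy-6-(3-methylbut-2-en-1-yl)-2H-chromen-2-one
Conditions: Grubbs II (5 mol %), 2-methyl-2-butene/CH2Cl2 (1:2), 40 °C, sealed tube, 12 h
Reagents that add atoms: 2-methyl-2-butene, CC=C(C)C
Why: Olefin cross-metathesis, in which the terminal allyl alkene is capped by excess 2-methyl-2-butene as the trisubstituted prenyl alkene with loss of propene, while the free phenol, the MOM ethers and the electron-poor coumarin C3=C4 bond are left alone and no alkene geometry arises.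

Step 8
Reactants: 11 3-[2,4-bis(methoxymethoxy)phenyl]-5-hydroxy-7-methoxy-6-(3-methylbut-2-en-1-yl)-2H-chromen-2-one
Product: 12 3-(2,4-dihydroxyphenyl)-5-hydroxy-7-methoxy-6-(3-methylbut-2-en-1-yl)-2H-chromen-2-one (CNP0305155.0)
Conditions: 3 M aq HCl/MeOH (1:6), 45 °C, 2 h, stopped at full conversion
Reagents that add atoms: none
Why: Acid-catalysed acetal (MOM ether) solvolysis cleaves both aryl MOM ethers as dimethoxymethane, while the aryl methyl ether, the lactone and, at this mild acidity, the prenyl group stay intact.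

**Compound list**
1 | 2,4,6-trimethoxybenzaldehyde | COc1cc(OC)c(C=O)c(OC)c1 | starting material
2 | 2,6-dihydroxy-4-methoxybenzaldehyde | COc1cc(O)c(C=O)c(O)c1 | intermediate
3 | 2-(allyloxy)-6-hydroxy-4-methoxybenzaldehyde | COc1cc(O)c(C=O)c(OCC=C)c1 | intermediate
4 | 2,4-dihydroxyphenylacetic acid | OC(=O)Cc1ccc(O)cc1O | starting material
5 | methoxymethyl 2-[2,4-bis(methoxymethoxy)phenyl]acetate | COCOC(=O)Cc1ccc(OCOC)cc1OCOC | intermediate
6 | 2-[2,4-bis(methoxymethoxy)phenyl]acetic acid | OC(=O)Cc1ccc(OCOC)cc1OCOC | intermediate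
7 | acetic 2-[2,4-bis(methoxymethoxy)phenyl]acetic anhydride (mixed anhydride, not isolated) | CC(=O)OC(=O)Cc1ccc(OCOC)cc1OCOC | intermediate
8 | 5-(allyloxy)-3-[2,4-bis(methoxymethoxy)phenyl]-7-methoxy-2H-chromen-2-one | COc1cc2oc(=O)c(-c3ccc(OCOC)cc3OCOC)cc2c(OCC=C)c1 | intermediate
9 | 6-allyl-3-[2,4-bis(methoxymethoxy)phenyl]-7-methoxy-6H-chromene-2,5-dione (racemic dienone, not isolated; its stereocentre is lost on enolisation) | COC1=CC2=C(C=C(c3ccc(OCOC)cc3OCOC)C(=O)O2)C(=O)C1CC=C | intermediate
10 | 6-allyl-3-[2,4-bis(methoxymethoxy)phenyl]-5-hydroxy-7-methoxy-2H-chromen-2-one | COc1cc2oc(=O)c(-c3ccc(OCOC)cc3OCOC)cc2c(O)c1CC=C | intermediate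
11 | 3-[2,4-bis(methoxymethoxy)phenyl]-5-hydroxy-7-methoxy-6-(3-methylbut-2-en-1-yl)-2H-chromen-2-one | COc1cc2oc(=O)c(-c3ccc(OCOC)cc3OCOC)cc2c(O)c1CC=C(C)C | intermediate
12 | 3-(2,4-dihydroxyphenyl)-5-hydroxy-7-methoxy-6-(3-methylbut-2-en-1-yl)-2H-chromen-2-one (achiral) | COc1cc2oc(=O)c(-c3ccc(O)cc3O)cc2c(O)c1CC=C(C)C | target

**Totals**
Total step count: 8.
Longest linear sequence: 6 steps (1 → 2 → 3 → 8 → 10 → 11 → 12; the branch 4 → 5 → 6 → 8 → … → 12 is equally long).

**Three steps most likely to fail, with fallbacks**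

Step 5 (Perkin condensation). The aldehyde is hindered and electron-rich, and the MOM acetals sit in hot Ac2O. The fallback sets out from 3 and 6 and comes back at 8. It makes the same C3–C4 bond by a discrete low-temperature enolate aldol addition instead of a thermal condensation. Acid 6 is methylated (MeI, K2CO3, DMF) to methyl 2-[2,4-bis(methoxymethoxy)phenyl]acetate F1. The phenol of 3 is silylated (TBSCl, imidazole, DMF) to 2-(allyloxy)-6-[(tert-butyldimethylsilyl)oxy]-4-methoxybenzaldehyde F2. The lithium enolate of F1 (LDA, THF, −78 °C) is added to F2 to give methyl 3-[2-(allyloxy)-6-[(tert-butyldimethylsilyl)oxy]-4-methoxyphenyl]-2-[2,4-bis(methoxymethoxy)phenyl]-3-hydroxypropanoate F3 as a diastereomer mixture, which does not matter. TBAF in THF frees the phenoxide, which lactonises onto the methyl ester to give 5-(allyloxy)-3-[2,4-bis(methoxymethoxy)phenyl]-4-hydroxy-7-methoxy-3,4-dihydro-2H-chromen-2-one F4. DBU (toluene, 60 °C) then dehydrates F4 by E1cB to 8.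

Step 6 (Claisen rearrangement). 200 °C on the fully built coumarin may cause decomposition or MOM loss. The fallback sets out from 3 and comes back at 12. It moves the rearrangement to the simple aldehyde and uses a protecting-group relay to keep the two ortho oxygens distinct. Compound 3 is silylated (TIPSCl, imidazole, DMF) to 2-(allyloxy)-4-methoxy-6-[(triisopropylsilyl)oxy]benzaldehyde F5. Heating F5 in PhNEt2 at 190 °C sends the allyl group to the only free ortho carbon, giving 3-allyl-2-hydroxy-4-methoxy-6-[(triisopropylsilyl)oxy]benzaldehyde F6. The new phenol is capped (MOMCl, i-Pr2NEt) to 3-allyl-4-methoxy-2-(methoxymethoxy)-6-[(triisopropylsilyl)oxy]benzaldehyde F7, and TBAF releases 3-allyl-6-hydroxy-4-methoxy-2-(methoxymethoxy)benzaldehyde F8. Condensation of F8 with 6 under the step 5 conditions gives 6-allyl-3-[2,4-bis(methoxymethoxy)phenyl]-7-methoxy-5-(methoxymethoxy)-2H-chromen-2-one F9. Cross-metathesis as in step 7 gives 3-[2,4-bis(methoxymethoxy)phenyl]-7-methoxy-5-(methoxymethoxy)-6-(3-methylbut-2-en-1-yl)-2H-chromen-2-one F10, and methanolic HCl as in step 8 removes all three MOM groups to give 12.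

Step 8 (acidic MOM removal beside a prenyl group ortho to a free phenol). The risk is chroman formation or HCl addition to the prenyl alkene. The fallback sets out from 10 and comes back at 12. It reverses the last two operations so that acid never meets the prenyl group. Compound 10 is deprotected first (3 M HCl/MeOH, 45 °C) to 6-allyl-3-(2,4-dihydroxyphenyl)-5-hydroxy-7-methoxy-2H-chromen-2-one F11; its monosubstituted allyl alkene cannot give a stabilised cation. Cross-metathesis of the free triphenol F11 with 2-methyl-2-butene (Hoveyda–Grubbs II, CH2Cl2/THF, 40 °C) then gives 12 under neutral conditions.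

**Further compounds**
F1 | step 5 | methyl 2-[2,4-bis(methoxymethoxy)phenyl]acetate | COC(=O)Cc1ccc(OCOC)cc1OCOC
F2 | step 5 | 2-(allyloxy)-6-[(tert-butyldimethylsilyl)oxy]-4-methoxybenzaldehyde | COc1cc(O[Si](C)(C)C(C)(C)C)c(C=O)c(OCC=C)c1
F3 | step 5 | methyl 3-[2-(allyloxy)-6-[(tert-butyldimethylsilyl)oxy]-4-methoxyphenyl]-2-[2,4-bis(methoxymethoxy)phenyl]-3-hydroxypropanoate (racemic syn/anti mixture) | COC(=O)C(c1ccc(OCOC)cc1OCOC)C(O)c1c(OCC=C)cc(OC)cc1O[Si](C)(C)C(C)(C)C
F4 | step 5 | 5-(allyloxy)-3-[2,4-bis(methoxymethoxy)phenyl]-4-hydroxy-7-methoxy-3,4-dihydro-2H-chromen-2-one (racemic cis/trans mixture) | COc1cc2OC(=O)C(c3ccc(OCOC)cc3OCOC)C(O)c2c(OCC=C)c1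
F5 | step 6 | 2-(allyloxy)-4-methoxy-6-[(triisopropylsilyl)oxy]benzaldehyde | COc1cc(O[Si](C(C)C)(C(C)C)C(C)C)c(C=O)c(OCC=C)c1
F6 | step 6 | 3-allyl-2-hydroxy-4-methoxy-6-[(triisopropylsilyl)oxy]benzaldehyde | COc1cc(O[Si](C(C)C)(C(C)C)C(C)C)c(C=O)c(O)c1CC=C
F7 | step 6 | 3-allyl-4-methoxy-2-(methoxymethoxy)-6-[(triisopropylsilyl)oxy]benzaldehyde | COc1cc(O[Si](C(C)C)(C(C)C)C(C)C)c(C=O)c(OCOC)c1CC=C
F8 | step 6 | 3-allyl-6-hydroxy-4-methoxy-2-(methoxymethoxy)benzaldehyde | COc1cc(O)c(C=O)c(OCOC)c1CC=C
F9 | step 6 | 6-allyl-3-[2,4-bis(methoxymethoxy)phenyl]-7-methoxy-5-(methoxymethoxy)-2H-chromen-2-one | COc1cc2oc(=O)c(-c3ccc(OCOC)cc3OCOC)cc2c(OCOC)c1CC=C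
F10 | step 6 | 3-[2,4-bis(methoxymethoxy)phenyl]-7-methoxy-5-(methoxymethoxy)-6-(3-methylbut-2-en-1-yl)-2H-chromen-2-one | COc1cc2oc(=O)c(-c3ccc(OCOC)cc3OCOC)cc2c(OCOC)c1CC=C(C)C
F11 | step 8 | 6-allyl-3-(2,4-dihydroxyphenyl)-5-hydroxy-7-methoxy-2H-chromen-2-one | COc1cc2oc(=O)c(-c3ccc(O)cc3O)cc2c(O)c1CC=C
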